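**Plan**
- Retrosynthesis: after removal of the two N-tosyl groups and the O-silyl group, the benzo ring of indole B is taken back to a 4-oxo-4,5,6,7-tetrahydroindole. Its pyrrole ring is then cut at N1–C7a and C3–C3a into 5-prenylcyclohexane-1,3-dione and a ring C α-aminoketone.
- The aminoketone is cut at the ring C–C(=O) bond (aryllithium plus Boc-glycine Weinreb amide) and at the ring C–indole A bond (Suzuki coupling).
- Enabling feature: the prenyl-bearing C6 of indole B is C5 of the dione, the one ring carbon on its mirror plane. Both carbonyls are therefore equivalent and the prenyl position is fixed without any arene regiochemistry.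
- Forward: ring C dibromide → monoketone → indole A attached → amine salt; prenyl arene → Birch reduction → dione. The pyrrole ring of indole B closes in step 10, its carbocycle is aromatised in steps 11–14, and one fluoride step unmasks the target.
- Stereochemistry: the target has no stereocentre. C6 (and later C4) of the tetrahydroindole intermediates are uncontrolled and disappear on aromatisation.

Key step: step 10

Remark: Weinreb amide 3 and 5-hydroxyindole 7 are taken as purchased; compounds 22–26 are racemic at the prenyl-bearing carbon, which is of no consequence for the achiral target.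

Step 1
Reactants: 1 1,2,4,5-tetramethoxybenzene
Product: 2 1,4-dibromo-2,3,5,6-tetramethoxybenzene
Conditions: Br2 (2.1 equiv), CH2Cl2, 0 °C → rt
Reagents that add atoms: bromine, BrBr
Why: Electrophilic aromatic bromination; the two open positions are each flanked by two methoxy groups and are the only sites available, so the para-dibromide should be the sole product.

Step 2
Reactants: 2 1,4-dibromo-2,3,5,6-tetramethoxybenzene; 3 N-Boc-glycine N-methoxy-N-methylamide
Product: 6 tert-butyl N-[2-(4-bromo-2,3,5,6-tetramethoxyphenyl)-2-oxoethyl]carbamate, via aryllithium 4 (not isolated), via N-magnesiated Weinreb amide 5 (not isolated)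
Conditions: 2: n-BuLi (1.0 equiv), THF, −78 °C; 3: i-PrMgCl (1.0 equiv), THF, −20 °C; combine at −78 °C → 0 °C; aq NH4Cl
Reagents that add atoms: none
Why: Mono bromine–lithium exchange followed by Weinreb ketone synthesis; prior N-deprotonation of the carbamate keeps the aryllithium from being quenched, and the chelated tetrahedral adduct stops the addition at the ketone.

Step 3
Reactants: 7 5-hydroxyindole
Product: 8 5-(triisopropylsilyloxy)-1H-indole
Conditions: TIPSCl, imidazole, DMF, rt
Reagents that add atoms: triisopropylsilyl chloride, CC(C)[Si](Cl)(C(C)C)C(C)C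
Why: Imidazole-mediated O-silylation of the phenol; the weakly acidic indole N–H does not react under these conditions.

Step 4
Reactants: 8 5-(triisopropylsilyloxy)-1H-indole
Product: 10 3-iodo-1-tosyl-5-(triisopropylsilyloxy)indole, via 3-iodoindole 9 (not isolated)
Conditions: NIS, THF, 0 °C, dark; then NaH, TsCl, 0 °C → rt
Reagents that add atoms: N-iodosuccinimide, O=C1CCC(=O)N1I; p-toluenesulfonyl chloride, Cc1ccc(S(=O)(=O)Cl)cc1
Why: Electrophilic iodination at C3, the most nucleophilic indole carbon, then N-sulfonylation of the indolide anion, which also stabilises the labile 3-iodoindole.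

Step 5
Reactants: 10 3-iodo-1-tosyl-5-(triisopropylsilyloxy)indole
Product: 12 3-(4,4,5,5-tetramethyl-1,3,2-dioxaborolan-2-yl)-1-tosyl-5-(triisopropylsilyloxy)indole, via indol-3-ylmagnesium chloride 11 (not isolated)
Conditions: i-PrMgCl·LiCl, THF, −40 °C; then i-PrOBpin, −40 °C → rt; aq NH4Cl
Reagents that add atoms: 2-isopropoxy-4,4,5,5-tetramethyl-1,3,2-dioxaborolane, CC(C)OB1OC(C)(C)C(C)(C)O1
Why: Iodine–magnesium exchange followed by borylation with an alkoxyboronate; the N-sulfonyl group keeps the 3-magnesio species stable at low temperature.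

Step 6
Reactants: 6 tert-butyl N-[2-(4-bromo-2,3,5,6-tetramethoxyphenyl)-2-oxoethyl]carbamate; 12 indol-3-yl pinacol boronate
Product: 13 tert-butyl N-[2-oxo-2-[2,3,5,6-tetramethoxy-4-(1-tosyl-5-triisopropylsilyloxyindol-3-yl)phenyl]ethyl]carbamate
Conditions: Pd(OAc)2 (5 mol %), SPhos (10 mol %), K3PO4, toluene/H2O (10:1), 90 °C
Reagents that add atoms: none
Why: Suzuki–Miyaura coupling; the dialkylbiarylphosphine ligand is suited to the di-ortho-methoxy bromide, whose para ketone assists oxidative addition, and carbamate, silyl ether and sulfonamide should tolerate the phosphate base.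

Step 7
Reactants: 13 Boc-protected biaryl aminoketone
Product: 14 2-amino-1-[2,3,5,6-tetramethoxy-4-(1-tosyl-5-triisopropylsilyloxyindol-3-yl)phenyl]ethanone hydrochloride
Conditions: 4 M HCl in dioxane, CH2Cl2, 0 °C → rt; evaporate, triturate with Et2O
Reagents that add atoms: hydrogen chloride, Cl
Why: Acidolysis of the Boc carbamate; the aryl silyl ether and the N-sulfonyl group are stable to anhydrous HCl, and isolation as the salt prevents self-condensation of the aminoketone.

Step 8
Reactants: 15 1-bromo-3,5-dimethoxybenzene; 16 prenyl bromide (1-bromo-3-methylbut-2-ene)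
Product: 18 1,3-dimethoxy-5-(3-methylbut-2-enyl)benzene, via aryl Grignard reagent 17 (not isolated)
Conditions: Mg, cat. I2, THF, reflux; then CuI (10 mol %), 16, −20 °C → rt
Reagents that add atoms: none
Why: Grignard formation and copper-catalysed allylic substitution; attack at the unsubstituted α-carbon of prenyl bromide (SN2) is favoured over the fully substituted γ-carbon, giving the linear prenyl arene.

Step 9
Reactants: 18 1,3-dimethoxy-5-(3-methylbut-2-enyl)benzene
Product: 20 5-(3-methylbut-2-enyl)cyclohexane-1,3-dione, via Birch diene 19 (not isolated)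
Conditions: Li, NH3(l), THF, t-BuOH, −78 → −33 °C; NH4Cl; then 1 M aq HCl, THF, rt
Reagents that add atoms: water, O
Why: Birch reduction leaves both methoxy groups on the surviving double bonds and does not touch the isolated trisubstituted alkene, and dilute-acid hydrolysis of the bis-enol ether releases the 1,3-dione; t-BuOH as proton source avoids amide-induced alkene migration.

Step 10
Reactants: 14 aminoketone hydrochloride; 20 5-(3-methylbut-2-enyl)cyclohexane-1,3-dione
Product: 23 racemic 3-aryl-6-(3-methylbut-2-enyl)-1,5,6,7-tetrahydroindol-4-one (aryl = 2,3,5,6-tetramethoxy-4-(1-tosyl-5-triisopropylsilyloxyindol-3-yl)phenyl), via free aminoketone 21 (not isolated), via enaminone 22 (not isolated)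
Conditions: NaOAc, AcOH, 90 °C, argon; 14 added in portions to excess 20
Reagents that add atoms: none
Why: Acetate frees amine 21 at low concentration, and it condenses with one of the two equivalent carbonyls of 20 to the vinylogous amide 22, forming N1–C7a. The nucleophilic α-carbon of 22 (former C2 of the dione) then adds to the aryl ketone in an aldol-type 5-exo-trig closure that forms C3–C3a, and loss of water aromatises the pyrrole; this is the Knorr-type condensation of α-aminoketones with cyclohexane-1,3-diones to 4-oxotetrahydroindoles. No stereocentre is controlled: C6 becomes stereogenic only because the two carbonyls are differentiated, so 23 is racemic, which does not matter because C6 becomes sp2 in step 14. The selectivity needed is regiochemical (ring C at C3, prenyl at C6), and the substrates secure it: only nitrogen can open the sequence on the dione, the aminoketone offers a single electrophilic carbon for the second bond, and the dione is symmetric about C5. Portionwise addition of the salt to excess dione suppresses dihydropyrazine formation, and the di-ortho-methoxy ketone, twisted out of conjugation with ring C, should remain electrophilic enough for the intramolecular attack.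

Step 11
Reactants: 23 tetrahydroindol-4-one
Product: 24 racemic 1-tosyl derivative of 23
Conditions: NaH, THF, 0 °C; TsCl, 0 °C → rt
Reagents that add atoms: p-toluenesulfonyl chloride, Cc1ccc(S(=O)(=O)Cl)cc1
Why: N-Sulfonylation of the sodium salt of the pyrrole N–H; it removes the vinylogous-amide donation that would otherwise make the C4 carbonyl inert to borohydride.

Step 12
Reactants: 24 N-tosyl tetrahydroindol-4-one
Product: 25 4-hydroxy-4,5,6,7-tetrahydroindole (mixture of C4/C6 diastereomers, racemic)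
Conditions: NaBH4, MeOH/THF, 0 °C → rt
Reagents that add atoms: none
Why: Borohydride reduction of the now ketone-like C4 carbonyl; the carbinol configuration relative to C6 is left uncontrolled because both centres are removed in the next two steps.

Step 13
Reactants: 25 4-hydroxy-4,5,6,7-tetrahydroindole
Product: 26 racemic 1-tosyl-3-aryl-6-(3-methylbut-2-enyl)-6,7-dihydroindole (C4=C5 alkene)
Conditions: TsOH·H2O (10 mol %), toluene, 60 °C
Reagents that add atoms: none
Why: Acid-catalysed E1 dehydration through the pyrrole-stabilised C4 cation; catalytic acid at moderate temperature should spare the prenyl alkene.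

Step 14
Reactants: 26 6,7-dihydroindole
Product: 27 3-[2,3,5,6-tetramethoxy-4-(1-tosyl-5-triisopropylsilyloxyindol-3-yl)phenyl]-6-(3-methylbut-2-enyl)-1-tosylindole
Conditions: DDQ (1.1 equiv), toluene, rt
Reagents that add atoms: none
Why: DDQ dehydrogenation (hydride abstraction from C7 or C6, then proton loss), driven by formation of the benzenoid ring; one equivalent at room temperature limits attack at the prenyl methylene.

Step 15
Reactants: 27 bis-N-tosyl O-silyl precursor
Product: 28 3-[2,3,5,6-tetramethoxy-4-[6-(3-methylbut-2-enyl)-1H-indol-3-yl]phenyl]-1H-indol-5-ol (target)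
Conditions: TBAF (excess), THF, 65 °C, argon; aq NH4Cl
Reagents that add atoms: none
Why: Fluoride-mediated desilylation of the aryl silyl ether and N-desulfonylation of both indoles (attack of fluoride at silicon and at sulfur) in one operation; methoxy and prenyl groups are inert.

**Compound list**
1 | 1,2,4,5-tetramethoxybenzene | COc1cc(OC)c(OC)cc1OC | starting material
2 | 1,4-dibromo-2,3,5,6-tetramethoxybenzene | COc1c(Br)c(OC)c(OC)c(Br)c1OC | intermediate
3 | tert-butyl N-[2-(methoxy(methyl)amino)-2-oxoethyl]carbamate (N-Boc-glycine Weinreb amide) | CON(C)C(=O)CNC(=O)OC(C)(C)C | starting material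
4 | (4-bromo-2,3,5,6-tetramethoxyphenyl)lithium | [Li]c1c(OC)c(OC)c(Br)c(OC)c1OC | intermediate
5 | N-chloromagnesio derivative of 3 | CON(C)C(=O)CN([Mg]Cl)C(=O)OC(C)(C)C | intermediate
6 | tert-butyl N-[2-(4-bromo-2,3,5,6-tetramethoxyphenyl)-2-oxoethyl]carbamate | CC(C)(C)OC(=O)NCC(=O)c1c(OC)c(OC)c(Br)c(OC)c1OC | intermediate
7 | 5-hydroxyindole | Oc1ccc2[nH]ccc2c1 | starting material
8 | 5-(triisopropylsilyloxy)-1H-indole | CC(C)[Si](Oc1ccc2[nH]ccc2c1)(C(C)C)C(C)C | intermediate
9 | 3-iodo-5-(triisopropylsilyloxy)-1H-indole | Ic1c[nH]c2ccc(O[Si](C(C)C)(C(C)C)C(C)C)cc12 | intermediate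
10 | 3-iodo-1-tosyl-5-(triisopropylsilyloxy)indole | Ic1cn(S(=O)(=O)c2ccc(C)cc2)c2ccc(O[Si](C(C)C)(C(C)C)C(C)C)cc12 | intermediate
11 | [1-tosyl-5-(triisopropylsilyloxy)indol-3-yl]magnesium chloride | Cl[Mg]c1cn(S(=O)(=O)c2ccc(C)cc2)c2ccc(O[Si](C(C)C)(C(C)C)C(C)C)cc12 | intermediate
12 | 3-(4,4,5,5-tetramethyl-1,3,2-dioxaborolan-2-yl)-1-tosyl-5-(triisopropylsilyloxy)indole | CC1(C)OB(c2cn(S(=O)(=O)c3ccc(C)cc3)c3ccc(O[Si](C(C)C)(C(C)C)C(C)C)cc23)OC1(C)C | intermediate
13 | tert-butyl N-[2-oxo-2-[2,3,5,6-tetramethoxy-4-(1-tosyl-5-triisopropylsilyloxyindol-3-yl)phenyl]ethyl]carbamate | CC(C)(C)OC(=O)NCC(=O)c1c(OC)c(OC)c(-c2cn(S(=O)(=O)c3ccc(C)cc3)c3ccc(O[Si](C(C)C)(C(C)C)C(C)C)cc23)c(OC)c1OC | intermediate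
14 | 2-amino-1-[2,3,5,6-tetramethoxy-4-(1-tosyl-5-triisopropylsilyloxyindol-3-yl)phenyl]ethanone hydrochloride | Cl.NCC(=O)c1c(OC)c(OC)c(-c2cn(S(=O)(=O)c3ccc(C)cc3)c3ccc(O[Si](C(C)C)(C(C)C)C(C)C)cc23)c(OC)c1OC | intermediate
15 | 1-bromo-3,5-dimethoxybenzene | COc1cc(Br)cc(OC)c1 | starting material
16 | prenyl bromide (1-bromo-3-methylbut-2-ene) | CC(C)=CCBr | starting material
17 | (3,5-dimethoxyphenyl)magnesium bromide | COc1cc([Mg]Br)cc(OC)c1 | intermediate
18 | 1,3-dimethoxy-5-(3-methylbut-2-enyl)benzene | COc1cc(CC=C(C)C)cc(OC)c1 | intermediate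
19 | 1,5-dimethoxy-3-(3-methylbut-2-enyl)cyclohexa-1,4-diene | COC1=CC(CC=C(C)C)C=C(OC)C1 | intermediate
20 | 5-(3-methylbut-2-enyl)cyclohexane-1,3-dione | O=C1CC(CC=C(C)C)CC(=O)C1 | intermediate
21 | 2-amino-1-[2,3,5,6-tetramethoxy-4-(1-tosyl-5-triisopropylsilyloxyindol-3-yl)phenyl]ethanone (free base) | NCC(=O)c1c(OC)c(OC)c(-c2cn(S(=O)(=O)c3ccc(C)cc3)c3ccc(O[Si](C(C)C)(C(C)C)C(C)C)cc23)c(OC)c1OC | intermediate
22 | racemic 3-[[2-oxo-2-(aryl)ethyl]amino]-5-(3-methylbut-2-enyl)cyclohex-2-en-1-one (aryl as in 21) | O=C1C=C(NCC(=O)c2c(OC)c(OC)c(-c3cn(S(=O)(=O)c4ccc(C)cc4)c4ccc(O[Si](C(C)C)(C(C)C)C(C)C)cc34)c(OC)c2OC)CC(CC=C(C)C)C1 | intermediate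
23 | racemic 3-[2,3,5,6-tetramethoxy-4-(1-tosyl-5-triisopropylsilyloxyindol-3-yl)phenyl]-6-(3-methylbut-2-enyl)-1,5,6,7-tetrahydroindol-4-one | COc1c(OC)c(-c2cn(S(=O)(=O)c3ccc(C)cc3)c3ccc(O[Si](C(C)C)(C(C)C)C(C)C)cc23)c(OC)c(OC)c1-c1c[nH]c2c1C(=O)CC(CC=C(C)C)C2 | intermediate
24 | racemic 1-tosyl derivative of 23 | COc1c(OC)c(-c2cn(S(=O)(=O)c3ccc(C)cc3)c3ccc(O[Si](C(C)C)(C(C)C)C(C)C)cc23)c(OC)c(OC)c1-c1cn(S(=O)(=O)c3ccc(C)cc3)c2c1C(=O)CC(CC=C(C)C)C2 | intermediate
25 | 4-hydroxy-1-tosyl-4,5,6,7-tetrahydroindole analogue of 24 (diastereomer mixture) | COc1c(OC)c(-c2cn(S(=O)(=O)c3ccc(C)cc3)c3ccc(O[Si](C(C)C)(C(C)C)C(C)C)cc23)c(OC)c(OC)c1-c1cn(S(=O)(=O)c3ccc(C)cc3)c2c1C(O)CC(CC=C(C)C)C2 | intermediate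
26 | racemic 1-tosyl-3-aryl-6-(3-methylbut-2-enyl)-6,7-dihydroindole | COc1c(OC)c(-c2cn(S(=O)(=O)c3ccc(C)cc3)c3ccc(O[Si](C(C)C)(C(C)C)C(C)C)cc23)c(OC)c(OC)c1-c1cn(S(=O)(=O)c3ccc(C)cc3)c2c1C=CC(CC=C(C)C)C2 | intermediate
27 | 3-[2,3,5,6-tetramethoxy-4-(1-tosyl-5-triisopropylsilyloxyindol-3-yl)phenyl]-6-(3-methylbut-2-enyl)-1-tosylindole | COc1c(OC)c(-c2cn(S(=O)(=O)c3ccc(C)cc3)c3ccc(O[Si](C(C)C)(C(C)C)C(C)C)cc23)c(OC)c(OC)c1-c1cn(S(=O)(=O)c3ccc(C)cc3)c2cc(CC=C(C)C)ccc12 | intermediate
28 | 3-[2,3,5,6-tetramethoxy-4-[6-(3-methylbut-2-enyl)-1H-indol-3-yl]phenyl]-1H-indol-5-ol | COc1c(OC)c(-c2c[nH]c3ccc(O)cc23)c(OC)c(OC)c1-c1c[nH]c2cc(CC=C(C)C)ccc12 | target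

**Step count**
Total: 15 steps. Longest linear sequence: 11 steps (3, 4, 5, 6, 7, 10, 11, 12, 13, 14, 15, from 5-hydroxyindole).

**Steps most likely to fail**

Step 10. The ring closure may stall at enaminone 22 because the ketone carbon is shielded by two ortho methoxy groups, or the liberated aminoketone may dimerise to a dihydropyrazine before the dione captures it. Fallback: the aryl-bearing carbon is offered as a nitroalkene instead of a ketone, so no free aminoketone is ever present. Dibromide 2 is monolithiated as in step 2 and formylated with DMF to 4-bromo-2,3,5,6-tetramethoxybenzaldehyde F1. Suzuki coupling of F1 with boronate 12 under the step 6 conditions gives 2,3,5,6-tetramethoxy-4-(1-tosyl-5-triisopropylsilyloxyindol-3-yl)benzaldehyde F2. Henry condensation with nitromethane (NH4OAc, AcOH, 90 °C) gives the (E)-2-nitrovinyl arene F3. Heating F3 with dione 20 and NH4OAc in ethanol forms 3-amino-5-(3-methylbut-2-enyl)cyclohex-2-en-1-one F4 in the flask. Its α-carbon adds to the nitroalkene (C3–C3a) and its nitrogen then closes onto the nitronate carbon with loss of nitroxyl and water (Grob–Camenzind-type pyrrole synthesis), returning to the route at 23.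

Step 6. Transmetalation at the di-ortho-substituted palladium centre may be slow, so that protodeboronation of the indol-3-yl boronate or base-induced loss of the aryl silyl ether overtakes the coupling. Fallback: a base-free and water-free Negishi coupling. Iodide 10 is converted to the magnesium reagent 11 as in step 5 and transmetalated with ZnCl2 to [1-tosyl-5-(triisopropylsilyloxy)indol-3-yl]zinc chloride F5. F5 is coupled with bromide 6 (Pd(OAc)2, SPhos, THF, 50 °C) and returns to the route at 13, which also removes step 5.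

Step 14. Over-oxidation is possible: once the ring is aromatic the quinone may abstract hydride from the allylic–benzylic methylene of the prenyl group, or accept an electron from the electron-rich ring C. Fallback: the extra unsaturation is introduced at the ketone stage and the oxygen is removed afterwards, bypassing steps 12–14. Ketone 24 is converted (TMSOTf, Et3N, CH2Cl2) into the 4-trimethylsilyloxy-6,7-dihydroindole F6. Saegusa–Ito oxidation (Pd(OAc)2, MeCN) gives the enone, which tautomerises to the 4-hydroxy-6-prenyl-1-tosylindole F7. Triflation (Tf2O, pyridine) gives the aryl triflate F8. Palladium-catalysed transfer hydrogenolysis (Pd(OAc)2, dppf, HCO2H, Et3N, DMF, 60 °C) removes the triflate and returns to the route at 27.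

**Further compounds**
F1 | step 10 | 4-bromo-2,3,5,6-tetramethoxybenzaldehyde | O=Cc1c(OC)c(OC)c(Br)c(OC)c1OC
F2 | step 10 | 2,3,5,6-tetramethoxy-4-(1-tosyl-5-triisopropylsilyloxyindol-3-yl)benzaldehyde | O=Cc1c(OC)c(OC)c(-c2cn(S(=O)(=O)c3ccc(C)cc3)c3ccc(O[Si](C(C)C)(C(C)C)C(C)C)cc23)c(OC)c1OC
F3 | step 10 | 3-[2,3,5,6-tetramethoxy-4-[(E)-2-nitrovinyl]phenyl]-1-tosyl-5-(triisopropylsilyloxy)indole | O=[N+]([O-])/C=C/c1c(OC)c(OC)c(-c2cn(S(=O)(=O)c3ccc(C)cc3)c3ccc(O[Si](C(C)C)(C(C)C)C(C)C)cc23)c(OC)c1OC
F4 | step 10 | 3-amino-5-(3-methylbut-2-enyl)cyclohex-2-en-1-one | NC1=CC(=O)CC(CC=C(C)C)C1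
F5 | step 6 | [1-tosyl-5-(triisopropylsilyloxy)indol-3-yl]zinc chloride | Cl[Zn]c1cn(S(=O)(=O)c2ccc(C)cc2)c2ccc(O[Si](C(C)C)(C(C)C)C(C)C)cc12
F6 | step 14 | 1-tosyl-3-aryl-4-(trimethylsilyloxy)-6-(3-methylbut-2-enyl)-6,7-dihydroindole | COc1c(OC)c(-c2cn(S(=O)(=O)c3ccc(C)cc3)c3ccc(O[Si](C(C)C)(C(C)C)C(C)C)cc23)c(OC)c(OC)c1-c1cn(S(=O)(=O)c3ccc(C)cc3)c2c1C(O[Si](C)(C)C)=CC(CC=C(C)C)C2
F7 | step 14 | 1-tosyl-3-aryl-6-(3-methylbut-2-enyl)indol-4-ol | COc1c(OC)c(-c2cn(S(=O)(=O)c3ccc(C)cc3)c3ccc(O[Si](C(C)C)(C(C)C)C(C)C)cc23)c(OC)c(OC)c1-c1cn(S(=O)(=O)c3ccc(C)cc3)c2cc(CC=C(C)C)cc(O)c12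
F8 | step 14 | 1-tosyl-3-aryl-6-(3-methylbut-2-enyl)indol-4-yl trifluoromethanesulfonate | COc1c(OC)c(-c2cn(S(=O)(=O)c3ccc(C)cc3)c3ccc(O[Si](C(C)C)(C(C)C)C(C)C)cc23)c(OC)c(OC)c1-c1cn(S(=O)(=O)c3ccc(C)cc3)c2cc(CC=C(C)C)cc(OS(=O)(=O)C(F)(F)F)c12
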